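**Assumptions**
- Leuconaphthazarin (the reduced form of naphthazarin) is taken to exist and react as its 2,3-dihydro keto tautomer, compound **8**. This is an enolizable, dearomatized bis-ketone in which C2 and C3 are equivalent.
- The antipode of Ipc2BCl that delivers the (S)-carbinol is taken to be (–)-Ipc2BCl, from (+)-α-pinene. The opposite antipode would give the shikonin (R) series. This needs confirmation by HPLC or Mosher analysis.

## Retrosynthetic overview
1. Target **12** comes from O-acylation of alkannin **10** with 3,3-dimethylacryloyl chloride.
2. **10** comes from dehydrogenation of aldol **9**. **9** comes from a reagent-controlled asymmetric boron aldol between the symmetric dihydronaphthazarin **8** and 4-methylpent-3-enal **7**. This step desymmetrizes C2/C3 of the dearomatized tautomer and sets the carbinol stereocentre.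
3. **8** comes from reduction of naphthazarin **3**, and **3** from a hydroquinone/maleic anhydride double Friedel–Crafts annulation. This is the only ring-forming step; the bicyclic core is made first.
4. **7** comes from isobutenylmagnesium bromide and ethylene oxide, then oxidation.

## Forward route

**Step 1**
- Reactants: **1** hydroquinone; **2** maleic anhydride
- Product: **3** naphthazarin (5,8-dihydroxy-1,4-naphthoquinone)
- Conditions: AlCl3/NaCl melt, 180 °C, 15 min; then ice/aq. HCl
- Reagents that add atoms: none
- Why: Double intermolecular then intramolecular Friedel–Crafts acylation with loss of H2O (Zahn-type melt condensation) keeps the maleic C=C, so the product is already at the naphthazarin oxidation level. No stereocentre is involved.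

**Step 2**
- Reactants: **4** 2-methylprop-1-enylmagnesium bromide; **5** ethylene oxide
- Product: **6** 4-methylpent-3-en-1-ol
- Conditions: CuI (10 mol%), THF, –20 → 0 °C; then aq. NH4Cl
- Reagents that add atoms: none beyond the listed reactants
- Why: Cu-catalysed opening of an epoxide at its unhindered carbon by a vinyl Grignard gives a homoallylic alcohol with the trisubstituted alkene intact.

**Step 3**
- Reactants: **6**
- Product: **7** 4-methylpent-3-enal
- Conditions: Dess–Martin periodinane, NaHCO3, CH2Cl2, 0 °C → rt; filter, distil or use crude
- Reagents that add atoms: none
- Why: Buffered mild oxidation avoids isomerization of the β,γ-enal into conjugation and leaves the alkene untouched.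

**Step 4**
- Reactants: **3**
- Product: **8** 5,8-dihydroxy-2,3-dihydronaphthalene-1,4-dione (dihydro keto tautomer of leuconaphthazarin)
- Conditions: Na2S2O4, H2O/Et2O, rt, N2; extract and dry under Ar; use immediately
- Reagents that add atoms: none (only H is added)
- Why: Two-electron, two-proton reduction of the quinone gives the leuco compound, which tautomerizes to the symmetric dihydro ketone. This dearomatizes the quinone-bearing ring and creates two equivalent enolizable CH2 groups.

**Step 5**
- Reactants: **8**; **7**
- Product: **9** (S)-carbinol aldol adduct, 2-[(1S)-1-hydroxy-4-methylpent-3-enyl]-5,8-dihydroxy-2,3-dihydronaphthalene-1,4-dione. The ring C2 epimers are not defined.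
- Conditions: (–)-Ipc2BCl (3.5 equiv), Et3N (4.5 equiv), CH2Cl2/Et2O, 0 °C, 2 h; then –78 °C, add **7** (0.9 equiv); –78 → –23 °C, 16 h; pH 7 buffer/MeOH workup
- Reagents that add atoms: none
- Why: Proposed new method: the Ipc2B enolate forms at C2 of **8** (extra equivalents borylate the peri-phenols). It adds to **7** through a chair, Zimmerman–Traxler-type transition state in which the isopinocampheyl ligands fix the aldehyde face, giving the (S)-carbinol. The closest known reactions are the Paterson Ipc2BCl/Et3N asymmetric aldol of ketones and the Marschalk hydroxyalkylation of leucoquinones. Sub-stoichiometric aldehyde and –78 °C limit bis-aldol at C3 and E1cB dehydration, and the C2 epimers are erased in Step 6.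

**Step 6**
- Reactants: **9**
- Product: **10** alkannin, (S)-5,8-dihydroxy-2-(1-hydroxy-4-methylpent-3-enyl)-1,4-naphthoquinone
- Conditions: Ag2O, CH2Cl2, rt, 30 min, dark; filter through Celite
- Reagents that add atoms: none
- Why: Enolization of the dihydro ketone to the aromatic leuco form, followed by mild Ag(I) oxidation, is net dehydrogenation to the naphthazarin (Marschalk-type aromatization/oxidation). The non-basic, non-acidic conditions preserve the carbinol stereocentre, and C2 becomes sp2.

**Step 7**
- Reactants: **10**; **11** 3,3-dimethylacryloyl chloride
- Product: **12** alkannin β,β-dimethylacrylate (target)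
- Conditions: pyridine, CH2Cl2, 0 °C, 1 h
- Reagents that add atoms: none beyond the listed reactants
- Why: Chemoselective O-acylation of the free secondary alcohol. The peri-phenols are strongly H-bonded and do not react at 0 °C with 1.1 equiv of acid chloride. The C–O bond is not broken, so the (S) configuration is retained.

## Compound list
1 | hydroquinone | Oc1ccc(O)cc1 | starting material
2 | maleic anhydride | O=C1C=CC(=O)O1 | starting material
3 | naphthazarin | O=C1C=CC(=O)c2c(O)ccc(O)c12 | intermediate
4 | 2-methylprop-1-enylmagnesium bromide | CC(C)=C[Mg]Br | starting material
5 | ethylene oxide | C1CO1 | starting material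
6 | 4-methylpent-3-en-1-ol | CC(C)=CCCO | intermediate
7 | 4-methylpent-3-enal | CC(C)=CCC=O | intermediate
8 | 5,8-dihydroxy-2,3-dihydronaphthalene-1,4-dione | O=C1CCC(=O)c2c(O)ccc(O)c12 | intermediate
9 | aldol adduct, (S)-carbinol (ring C2 undefined) | CC(C)=CC[C@H](O)C1CC(=O)c2c(O)ccc(O)c2C1=O | intermediate
10 | alkannin | CC(C)=CC[C@H](O)C1=CC(=O)c2c(O)ccc(O)c2C1=O | intermediate
11 | 3,3-dimethylacryloyl chloride | CC(C)=CC(=O)Cl | starting material
12 | alkannin β,β-dimethylacrylate | CC(C)=CC[C@H](OC(=O)C=C(C)C)C1=CC(=O)c2c(O)ccc(O)c2C1=O | target

## Checks
- Atom balance: **8** (C10H8O4) + **7** (C6H10O) = **9** (C16H18O5). **9** minus H2 gives **10** (C16H16O5). **10** + acid chloride minus HCl gives **12** (C21H22O6).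
- The (S) descriptor was derived from the target SMILES. The CIP priority order is O > quinone C > CH2 > H, and it is unchanged from **9** to **10** to **12**.
- The only stereocentre, the carbinol, is set in Step 5 and untouched afterwards (Steps 6 and 7 act elsewhere).

## Step count
- Total steps: 7.
- Longest linear sequence: 5 steps (Steps 1, 4, 5, 6, 7). The aldehyde branch is 2 steps.

## Three steps most likely to fail
1. **Step 5 (asymmetric aldol).** Risks are low ee, bis-aldol, dehydration to the alkylidene/Marschalk product, or poor enolization of the chelated ketone.
   - Fallback: change the approach. Start from 1,4,5,8-tetramethoxynaphthalene, do 2-lithiation/formylation, Brown asymmetric allylation, and Grubbs II cross-metathesis with 2-methyl-2-butene. Finish with oxidative demethylation and Step 7.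
2. **Step 1 (AlCl3/NaCl melt).** Yields are low to moderate, and the harsh conditions cause tarring.
   - Fallback: make 2,3-dichloronaphthazarin from 1,4-dimethoxybenzene and dichloromaleic anhydride, then dechlorinate and demethylate. Alternatively use commercial naphthazarin.
3. **Step 7 (esterification).** The carbinol adjacent to the quinone can racemize through a quinone methide, and the phenols can be acylated.
   - Fallback: lipase-catalysed (CAL-B) transesterification of **10** with vinyl 3,3-dimethylacrylate in MTBE, which needs no base or acid chloride.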